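**Numbering used throughout:** 1 2-hydroxy-4-methoxybenzaldehyde; 2 3-chloro-3-methylbut-1-yne; 3 aryl propargyl ether; 4 ortho-allenylphenol (not isolated); 5 chromene aldehyde; 6 (3S,4S)-epoxy aldehyde; 7 diol; 8 hydroxy aldehyde; 9 oxime; 10 hydroximoyl chloride; 11 4-ethenylphenyl acetate; 12 nitrile oxide (not isolated); 13 isoxazoline; 14 β-hydroxy imine (not isolated); 15 β-hydroxy ketone; 16 enone acetate; 17 target.

Assumption: 13 and 15 are carried as mixtures of two epimers at the carbon that becomes Cβ of the enone, because step 10 makes that carbon trigonal.

## Analysis of the target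

The target is a chalcone whose acyl-bearing benzene ring (ring A) is fused to a dihydropyran, giving a chroman (O1, C2, C3, C4, C4a to C8a). C2 carries two methyl groups, C3 a hydroxyl, C5 a methoxy group, and C8 (ortho to the ring oxygen) the (E)-3-(4-hydroxyphenyl)propenoyl chain. The only stereocentre is C3 (S), a secondary carbinol between the quaternary C2 and the benzylic C4. It relates to no other centre and cannot epimerise, but it has no neighbouring group through which it could be set by substrate control. The sensitive groups are the enone (a Michael acceptor), the free phenol, the C3 carbinol, which can dehydrate under strong acid, and the electron-rich arene, whose C6 is ortho to OMe and para to O1. The difficulties are three: setting C3 in high enantiomeric purity, placing four contiguous substituents on ring A, and building the enone without damage to the carbinol or the phenol. The strategy rests on the chain C8–C(=O)–Cα=Cβ–aryl. It is a dehydrated aldol, and its carbonyl carbon and aryl-bearing Cβ stand in the 1,3-relationship of C3 and C5 of a 3,5-diaryl-4,5-dihydroisoxazole. That ring can be assembled from a nitrile oxide on C8 and a styrene, and opened later at the N–O bond.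

## Retrosynthetic reasoning

**17 to 15.** The phenol is carried as its acetate (16), so that the styrene partner is a stable commercial monomer and no free phenol passes through the earlier steps. The Cα=Cβ bond of 16 is then cut by adding water back, which gives aldol 15 with the hydroxyl on Cβ. Forward, the loss of water has to give the E alkene and spare the C3 carbinol. This is achievable because the Cβ hydroxyl is benzylic and β to a ketone, while the C3 hydroxyl is neither.

**15 to 13.** The ketone and the Cβ hydroxyl of 15 are reconnected through nitrogen, so that C=O becomes C=N and the hydroxyl oxygen becomes the ring oxygen of isoxazoline 13. The gain is that the aldol is reached without any enolate. Forward, a reductive cleavage of the N–O bond gives imine 14, which hydrolyses to 15.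

**13 to 12 and 11.** The bond from the future carbonyl carbon to Cα and the O–Cβ bond are cut together in a retro-[3+2] step, which gives nitrile oxide 12 and styrene 11. The cut is made here because this is the one C–C bond between the two aryl halves that can be formed under nearly neutral conditions with predictable regiochemistry. Of the two pieces, 11 is bought. Nitrile oxide 12 goes back through hydroximoyl chloride 10 and oxime 9 to aldehyde 8, so the C8 carbon is needed at the aldehyde oxidation level.

**8 to 6.** The C4–H bond of 8 is traced to the benzylic C–O bond of epoxide 6, with the C3–O bond left untouched so that C3 keeps its configuration. A hydride that opens the epoxide also reduces the formyl group, so the disconnection passes through diol 7. The benzylic primary alcohol of 7 is then reoxidised selectively in the presence of the C3 carbinol.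

**6 to 5.** Both C–O bonds of the epoxide are cut, leaving the cis C3=C4 alkene of chromene 5. The stereocentre is set here because a cis alkene held in a 2,2-dimethylchromene is a privileged substrate for Jacobsen–Katsuki epoxidation, and C3 offers no other handle. The forward reaction has to distinguish the two faces of the alkene and tolerate the formyl group.

**5 to 1 and 2.** The pyran ring is opened at C4–C4a through allene 4, back to aryl propargyl ether 3. The ether O–C bond is then cut to give phenol 1 and propargylic chloride 2. The regiochemistry is safe because 1 has only one free position ortho to the hydroxyl, and this position becomes C4a. Ring A is therefore bought with its methoxy group and C8 carbon already in place.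

## Alternatives that were turned down

**Alternative 1: ring A by vinylketene–alkynyl ether benzannulation.**
- **Disconnection:** ring A itself is taken apart into a diazo ketone and an alkyne.
- **Key step:** irradiation of (3E)-1-diazohex-3-ene-2,5-dione A2 triggers a Wolff rearrangement to an acetyl-substituted vinylketene, which forms C6–C7. The ketene adds to the alkynyl ether (2S)-2-(3-methoxyprop-2-yn-1-yl)-3,3-dimethyloxirane A3, forming C8a–C4a and C5–C6. The cyclobutenone then opens (4π) and recloses (6π), forming C8–C8a, to give phenol A1 with the epoxide side chain in place.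
- **For it:** it is convergent. The positions of all four ring substituents follow from the mechanism. The stereocentre arrives ready-made in A3, so no catalyst-controlled step is needed on a hindered chromene.
- **Against it:** A3 combines a 1-alkynyl ether and a trisubstituted epoxide, both acid-labile, and needs its own enantioselective synthesis. A2 carries a diazo group next to a doubly activated alkene and can consume itself by dipolar addition. A1 still needs a 6-endo epoxide opening by the phenol and then a base-mediated condensation to attach the cinnamoyl half.
- **Comparison:** on regiochemical certainty it is as strong as the chosen route. The chosen route matches it there, because 1 has a single free ortho position, and it buys the arene instead of building it. It also avoids photochemistry on a diazo compound and forms the enone without hydroxide.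

**Alternative 2: epoxidation of the acetyl chromene, then benzylic C–O cleavage.**
- **Disconnection:** the same stereo-defining disconnection as the chosen route, one carbon richer.
- **Key step:** 1-(5-methoxy-2,2-dimethyl-2H-chromen-8-yl)ethanone A5 is epoxidised with NaOCl and (S,S)-(salen)MnCl (trivalent manganese) to epoxy ketone A4. Cleavage of the benzylic C–O bond and a Claisen–Schmidt condensation of the acetyl group would follow.
- **For it:** it is the shortest plan, about half the step count of the chosen route. The aryl ketone tolerates both oxidant and hydrogenolysis better than an aldehyde, and the end game is the classical chalcone synthesis.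
- **Against it:** the condensation uses hydroxide, and the aldehyde partner has to carry a phenol protecting group that is removed afterwards, or else react as a deactivated phenoxide.
- **Comparison:** on step economy this alternative is clearly stronger, and on the stereocentre it is equal, since the chosen route sets C3 in the same way. What the chosen strategy offers in its place is an enone construction without enolate or hydroxide and with mechanistically fixed regiochemistry, using a stable commercial styrene. The second aryl group can also be varied at a late stage simply by changing the dipolarophile.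

**Alternative 3: ring A by 2-pyrone cycloaddition around the chiral pyran.**
- **Disconnection:** ring A is taken apart into a fused pyrone and a ketene acetal.
- **Key step:** the pyran-fused 2-pyrone ester A7 and 1,1-dimethoxyethene A8 combine in an inverse-demand [4+2] cycloaddition, forming C4a–C5 and C6–C7. Loss of CO2 and methanol then gives the aromatic ester A6.
- **For it:** the ester and the ring oxygen both direct the nucleophilic CH2 of A8 to the same pyrone carbon, so the methoxy group lands on C5. The carbinol is protected and set before the arene exists.
- **Against it:** A7 is a chiral bicyclic pyrone that needs a multistep synthesis of its own, and its 4-alkoxy substituent lowers its reactivity as an electron-poor diene. A6 is an ester, so the C8 carbon has to be reworked into a ketone before the same condensation as in alternative 2, and the silyl ether has to be removed.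
- **Comparison:** it is as good as the chosen route on ring regiochemistry, but it spends its effort on a ring that 1 supplies ready-made, and it ends with the base-mediated step that the chosen route avoids.

Key step: step 8

## Route

Step 1
Reactants: 1 2-hydroxy-4-methoxybenzaldehyde; 2 3-chloro-3-methylbut-1-yne
Product: 3 4-methoxy-2-[(2-methylbut-3-yn-2-yl)oxy]benzaldehyde
Conditions: 2 (2 equiv), DBU, CuCl2·2H2O (cat.), MeCN, 0 °C to rt
Reagents that add atoms: none
Why: Copper-catalysed O-alkylation of a phenol by a tertiary propargylic chloride, the usual entry to aryl 1,1-dimethylpropargyl ethers; DBU is basic enough to break the hydrogen bond between the phenol and the ortho formyl group, and the aldehyde is inert here.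

Step 2
Reactants: 3 4-methoxy-2-[(2-methylbut-3-yn-2-yl)oxy]benzaldehyde
Product: 5 5-methoxy-2,2-dimethyl-2H-chromene-8-carbaldehyde, via ortho-allenylphenol 4 (not isolated)
Conditions: PhNEt2, 185 °C
Reagents that add atoms: none
Why: Aromatic propargyl Claisen rearrangement; the [3,3] shift can end only at the one free ortho carbon and gives allene 4 after enolisation, which closes to the 2H-chromene by a 1,5-hydrogen shift and 6π oxa-electrocyclisation, both helped by the gem-dimethyl group.

Step 3
Reactants: 5 5-methoxy-2,2-dimethyl-2H-chromene-8-carbaldehyde
Product: 6 (3S,4S)-3,4-epoxy-5-methoxy-2,2-dimethylchroman-8-carbaldehyde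
Conditions: (S,S)-(salen)MnCl (5 mol%; salen = N,N'-bis(3,5-di-tert-butylsalicylidene)-1,2-cyclohexanediamine), 4-phenylpyridine N-oxide (20 mol%), aq. NaOCl buffered to pH 11.3, CH2Cl2, 0 °C
Reagents that add atoms: sodium hypochlorite, [Na+].[O-]Cl
Why: Jacobsen–Katsuki epoxidation of a cis alkene in a 2,2-dimethylchromene, one of its best substrate classes; the pentavalent oxo-manganese species formed from the trivalent manganese catalyst transfers oxygen to one face of the alkene, and the (S,S) catalyst is the enantiomer that gives 3S,4S epoxides from such chromenes, which sets C3. The formyl group, conjugated with both ring oxygens, should make the benzylic epoxide less prone to ionise.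

Step 4
Reactants: 6 (3S,4S)-3,4-epoxy-5-methoxy-2,2-dimethylchroman-8-carbaldehyde
Product: 7 (3S)-8-(hydroxymethyl)-5-methoxy-2,2-dimethylchroman-3-ol
Conditions: LiAlH4 (2 equiv), THF, 0 °C to rt; then H2O, aq. NaOH, H2O
Reagents that add atoms: none
Why: Hydride opens the epoxide by SN2 attack at the benzylic C4, since C3 is shielded by the adjacent quaternary C2; the C3–O bond is not touched, so C3 stays S. The aldehyde is reduced to the benzylic alcohol in the same operation.

Step 5
Reactants: 7 (3S)-8-(hydroxymethyl)-5-methoxy-2,2-dimethylchroman-3-ol
Product: 8 (3S)-3-hydroxy-5-methoxy-2,2-dimethylchroman-8-carbaldehyde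
Conditions: activated MnO2 (10 equiv), CH2Cl2, rt
Reagents that add atoms: none
Why: Manganese dioxide (tetravalent manganese) oxidises benzylic alcohols and leaves the saturated secondary C3 carbinol alone; the electron-rich arene speeds the benzylic oxidation.

Step 6
Reactants: 8 (3S)-3-hydroxy-5-methoxy-2,2-dimethylchroman-8-carbaldehyde
Product: 9 (E)-(3S)-3-hydroxy-5-methoxy-2,2-dimethylchroman-8-carbaldehyde oxime
Conditions: NH2OH·HCl, NaOAc, EtOH/H2O, rt
Reagents that add atoms: hydroxylamine hydrochloride, NO.Cl
Why: Oxime condensation of an aryl aldehyde under buffered conditions; the oxime geometry has no consequence for the later steps.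

Step 7
Reactants: 9 (E)-(3S)-3-hydroxy-5-methoxy-2,2-dimethylchroman-8-carbaldehyde oxime
Product: 10 (Z)-(3S)-N,3-dihydroxy-5-methoxy-2,2-dimethylchroman-8-carboximidoyl chloride
Conditions: NCS (1.05 equiv), DMF, 0 °C to rt
Reagents that add atoms: N-chlorosuccinimide, O=C1CCC(=O)N1Cl
Why: Chlorination of an aldoxime at carbon with NCS in DMF, the standard preparation of aryl hydroximoyl chlorides; one equivalent at low temperature favours the oxime over the ring, and the secondary alcohol is not oxidised by NCS alone.

Step 8
Reactants: 10 (Z)-(3S)-N,3-dihydroxy-5-methoxy-2,2-dimethylchroman-8-carboximidoyl chloride; 11 4-ethenylphenyl acetate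
Product: 13 4-[3-[(3S)-3-hydroxy-5-methoxy-2,2-dimethylchroman-8-yl]-4,5-dihydro-1,2-oxazol-5-yl]phenyl acetate (both epimers at the aryl-bearing ring carbon), via nitrile oxide 12 (not isolated)
Conditions: 11 (3 equiv), Et3N (1.2 equiv, added over several hours), CH2Cl2, 0 °C to rt
Reagents that add atoms: none
Why: Et3N removes HCl from 10 to give nitrile oxide 12, a 1,3-dipole that is consumed as it forms. 12 adds to the vinyl group of 11 in a concerted, asynchronous six-electron [3+2] cycloaddition, the closest known reaction type being the Huisgen nitrile oxide–alkene cycloaddition to 3,5-disubstituted 2-isoxazolines. The 4,5-dihydroisoxazole ring closes intermolecularly and suprafacially on both components, the dipole carbon bonding to the CH2 terminus (the future C(=O)–Cα bond) and the dipole oxygen to the benzylic carbon (the temporary O–Cβ bond). The regiochemistry the step needs, 5-aryl and not 4-aryl, is secured by the monosubstituted styrene, whose larger frontier-orbital coefficient and unhindered end are both at CH2, where the bulky carbon terminus of the dipole bonds. The new stereocentre at the aryl-bearing ring carbon is not controlled, because the only stereocentre of the dipole (C3 of the chroman) is remote, and both epimers are taken on since this carbon becomes trigonal in step 10. Chemoselectivity against dimerisation of 12 to the furoxan is the second requirement; it is addressed by slow addition of the base into an excess of 11 and helped by the ortho ring oxygen, which slows dimerisation of aryl nitrile oxides. The substrate holds no second alkene, because the chromene double bond was used up in step 3, and the free C3 hydroxyl and the aryl acetate do not react with the dipole or with Et3N under these conditions.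

Step 9
Reactants: 13 4-[3-[(3S)-3-hydroxy-5-methoxy-2,2-dimethylchroman-8-yl]-4,5-dihydro-1,2-oxazol-5-yl]phenyl acetate
Product: 15 4-[1-hydroxy-3-[(3S)-3-hydroxy-5-methoxy-2,2-dimethylchroman-8-yl]-3-oxopropyl]phenyl acetate (both carbinol epimers), via β-hydroxy imine 14 (not isolated)
Conditions: Mo(CO)6 (1 equiv), MeCN/H2O, 80 °C
Reagents that add atoms: water, O
Why: Reductive N–O cleavage of a 2-isoxazoline by Mo(CO)6 (zerovalent molybdenum) in wet acetonitrile gives imine 14, which hydrolyses to the β-hydroxy ketone; unlike hydrogenation over nickel or palladium, this reagent does not cleave the benzylic C–O bond. Any enone already formed by loss of water, or any acetate lost to the liberated ammonia, converges on 17 in steps 10 and 11.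

Step 10
Reactants: 15 4-[1-hydroxy-3-[(3S)-3-hydroxy-5-methoxy-2,2-dimethylchroman-8-yl]-3-oxopropyl]phenyl acetate
Product: 16 4-[(1E)-3-[(3S)-3-hydroxy-5-methoxy-2,2-dimethylchroman-8-yl]-3-oxoprop-1-en-1-yl]phenyl acetate
Conditions: TsOH·H2O (10 mol%), toluene, 70 °C
Reagents that add atoms: none
Why: Acid-catalysed dehydration of an aldol; the hydroxyl that leaves is benzylic and β to the ketone, the product is a fully conjugated chalcone, and the E alkene is strongly favoured thermodynamically. The C3 carbinol has neither activation and should survive catalytic acid at this temperature.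

Step 11
Reactants: 16 4-[(1E)-3-[(3S)-3-hydroxy-5-methoxy-2,2-dimethylchroman-8-yl]-3-oxoprop-1-en-1-yl]phenyl acetate
Product: 17 (2E)-1-[(3S)-3-hydroxy-5-methoxy-2,2-dimethylchroman-8-yl]-3-(4-hydroxyphenyl)prop-2-en-1-one
Conditions: K2CO3 (0.2 equiv), MeOH, 0 °C to rt; then aq. NH4Cl
Reagents that add atoms: none
Why: Base-catalysed transesterification of an aryl acetate with methanol, which is fast because phenoxide is a good leaving group; the enone cannot cyclise to a flavanone since the ortho oxygen is part of the pyran ring.

## Compound list

1 | 2-hydroxy-4-methoxybenzaldehyde | COc1ccc(C=O)c(O)c1 | starting material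
2 | 3-chloro-3-methylbut-1-yne | CC(C)(Cl)C#C | starting material
3 | 4-methoxy-2-[(2-methylbut-3-yn-2-yl)oxy]benzaldehyde | COc1ccc(C=O)c(OC(C)(C)C#C)c1 | intermediate
4 | 2-hydroxy-4-methoxy-3-(3-methylbuta-1,2-dien-1-yl)benzaldehyde | COc1ccc(C=O)c(O)c1C=C=C(C)C | intermediate (not isolated)
5 | 5-methoxy-2,2-dimethyl-2H-chromene-8-carbaldehyde | COc1ccc(C=O)c2c1C=CC(C)(C)O2 | intermediate
6 | (3S,4S)-3,4-epoxy-5-methoxy-2,2-dimethylchroman-8-carbaldehyde | COc1ccc(C=O)c2c1[C@@H]1O[C@@H]1C(C)(C)O2 | intermediate
7 | (3S)-8-(hydroxymethyl)-5-methoxy-2,2-dimethylchroman-3-ol | COc1ccc(CO)c2c1C[C@H](O)C(C)(C)O2 | intermediate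
8 | (3S)-3-hydroxy-5-methoxy-2,2-dimethylchroman-8-carbaldehyde | COc1ccc(C=O)c2c1C[C@H](O)C(C)(C)O2 | intermediate
9 | (E)-(3S)-3-hydroxy-5-methoxy-2,2-dimethylchroman-8-carbaldehyde oxime | COc1ccc(/C=N/O)c2c1C[C@H](O)C(C)(C)O2 | intermediate
10 | (Z)-(3S)-N,3-dihydroxy-5-methoxy-2,2-dimethylchroman-8-carboximidoyl chloride | COc1ccc(/C(Cl)=N/O)c2c1C[C@H](O)C(C)(C)O2 | intermediate
11 | 4-ethenylphenyl acetate | C=Cc1ccc(OC(C)=O)cc1 | starting material
12 | (3S)-3-hydroxy-5-methoxy-2,2-dimethylchroman-8-carbonitrile oxide | COc1ccc(C#[N+][O-])c2c1C[C@H](O)C(C)(C)O2 | intermediate (not isolated)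
13 | 4-[3-[(3S)-3-hydroxy-5-methoxy-2,2-dimethylchroman-8-yl]-4,5-dihydro-1,2-oxazol-5-yl]phenyl acetate, both epimers at the aryl-bearing ring carbon | COc1ccc(C2=NOC(c3ccc(OC(C)=O)cc3)C2)c2c1C[C@H](O)C(C)(C)O2 | intermediate
14 | 4-[1-hydroxy-3-[(3S)-3-hydroxy-5-methoxy-2,2-dimethylchroman-8-yl]-3-iminopropyl]phenyl acetate, both carbinol epimers | COc1ccc(C(=N)CC(O)c2ccc(OC(C)=O)cc2)c2c1C[C@H](O)C(C)(C)O2 | intermediate (not isolated)
15 | 4-[1-hydroxy-3-[(3S)-3-hydroxy-5-methoxy-2,2-dimethylchroman-8-yl]-3-oxopropyl]phenyl acetate, both carbinol epimers | COc1ccc(C(=O)CC(O)c2ccc(OC(C)=O)cc2)c2c1C[C@H](O)C(C)(C)O2 | intermediate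
16 | 4-[(1E)-3-[(3S)-3-hydroxy-5-methoxy-2,2-dimethylchroman-8-yl]-3-oxoprop-1-en-1-yl]phenyl acetate | COc1ccc(C(=O)/C=C/c2ccc(OC(C)=O)cc2)c2c1C[C@H](O)C(C)(C)O2 | intermediate
17 | (2E)-1-[(3S)-3-hydroxy-5-methoxy-2,2-dimethylchroman-8-yl]-3-(4-hydroxyphenyl)prop-2-en-1-one | COc1ccc(C(=O)/C=C/c2ccc(O)cc2)c2c1C[C@H](O)C(C)(C)O2 | target

## Step count and least certain steps

Total: 11 steps. Longest linear sequence: 11 steps, from 1 to 17. Compounds 2 and 11 enter as commercial reagents.

**Step 8 (key step).**
- **What may go wrong:** nitrile oxide 12 may dimerise to the furoxan faster than it is trapped, because a styrene is only a moderately reactive dipolarophile. Base-induced polymerisation of 11 would lower the trapping rate further.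
- **Fallback:** the cycloaddition is given up for a classical condensation. The fallback sets out from 8. MeMgBr (excess, THF, 0 °C) should give (3S)-8-(1-hydroxyethyl)-5-methoxy-2,2-dimethylchroman-3-ol F1. MnO2 should oxidise only its benzylic hydroxyl to 1-[(3S)-3-hydroxy-5-methoxy-2,2-dimethylchroman-8-yl]ethanone F2. Claisen–Schmidt condensation of F2 with commercial 4-(methoxymethoxy)benzaldehyde (KOH, EtOH) should give (2E)-1-[(3S)-3-hydroxy-5-methoxy-2,2-dimethylchroman-8-yl]-3-[4-(methoxymethoxy)phenyl]prop-2-en-1-one F3. HCl in MeOH removes the methoxymethyl group, and the route is rejoined at 17.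

**Step 7.**
- **What may go wrong:** electrophilic chlorination of the arene at C6 (ortho to the methoxy group, para to the ring oxygen) may compete with chlorination of the oxime carbon.
- **Fallback:** the halogenation–elimination path to the dipole is replaced by direct oxidative dehydrogenation. The fallback sets out from 9, which is treated with PhI(OAc)2 (CF3CO2H cat., MeOH, 0 °C) in the presence of excess 11. Nitrile oxide 12 forms without any chlorinating agent and is trapped in the same flask, so the route is rejoined at 13 and 10 is bypassed.

**Step 9.**
- **What may go wrong:** retro-aldol fragmentation of the metal-bound β-hydroxy imine or of the aldol at 80 °C would break the C–C bond just made. Incomplete hydrolysis of the imine is a smaller risk.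
- **Fallback:** the ring is opened at the C–O bond by base instead of at the N–O bond by reduction. The fallback sets out from 13. K2CO3 in MeOH should give 4-[3-[(3S)-3-hydroxy-5-methoxy-2,2-dimethylchroman-8-yl]-4,5-dihydro-1,2-oxazol-5-yl]phenol F4. LDA (excess, THF, −78 to 0 °C) deprotonates the ring CH2 and expels the ring oxygen from the benzylic carbon, giving (2E)-1-[(3S)-3-hydroxy-5-methoxy-2,2-dimethylchroman-8-yl]-3-(4-hydroxyphenyl)prop-2-en-1-one oxime F5. Aqueous TiCl3 (trivalent titanium) buffered with NH4OAc reduces the oxime N–O bond, the imine hydrolyses, and the route is rejoined at 17.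

**Step 3.**
- **What may go wrong:** the formyl group may be oxidised by hypochlorite or by the oxo-manganese species in competition with oxygen transfer to the alkene. The peri methoxy group at C5 may also lower the facial selectivity.
- **Fallback:** the aldehyde is masked and the reduction–reoxidation pair becomes unnecessary. The fallback sets out from 5. Ethylene glycol (TsOH cat., benzene, Dean–Stark) should give 2-(5-methoxy-2,2-dimethyl-2H-chromen-8-yl)-1,3-dioxolane F6. The same epoxidation should give 2-[(3S,4S)-3,4-epoxy-5-methoxy-2,2-dimethylchroman-8-yl]-1,3-dioxolane F7, which is taken on without chromatography. LiAlH4 should give (3S)-8-(1,3-dioxolan-2-yl)-5-methoxy-2,2-dimethylchroman-3-ol F8. NH2OH·HCl in aqueous EtOH cleaves the acetal and forms the oxime in one operation, so the route is rejoined at 9.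

**Step 4.**
- **What may go wrong:** Lewis-acid-assisted ionisation of the benzylic C–O bond before hydride delivery, followed by a 1,2-hydride shift to a chroman-3-one and its reduction, would erode the configuration at C3.
- **Fallback:** the hydride is replaced by catalytic hydrogenolysis. The fallback sets out from 6, which is treated with H2 (1 atm) over Pd/C (palladium on carbon, zerovalent palladium) in EtOAc with a trace of Et3N. This cleaves the strained benzylic C4–O bond on the metal surface without a cationic intermediate and should leave the electron-rich aryl aldehyde largely intact, so the route is rejoined at 8. Any material over-reduced to 7 is returned to 8 by step 5.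

## Further compounds

F1 | step 8 | (3S)-8-(1-hydroxyethyl)-5-methoxy-2,2-dimethylchroman-3-ol, both carbinol epimers | COc1ccc(C(C)O)c2c1C[C@H](O)C(C)(C)O2
F2 | step 8 | 1-[(3S)-3-hydroxy-5-methoxy-2,2-dimethylchroman-8-yl]ethanone | COc1ccc(C(C)=O)c2c1C[C@H](O)C(C)(C)O2
F3 | step 8 | (2E)-1-[(3S)-3-hydroxy-5-methoxy-2,2-dimethylchroman-8-yl]-3-[4-(methoxymethoxy)phenyl]prop-2-en-1-one | COc1ccc(C(=O)/C=C/c2ccc(OCOC)cc2)c2c1C[C@H](O)C(C)(C)O2
F0 | step 7 | none | none
F4 | step 9 | 4-[3-[(3S)-3-hydroxy-5-methoxy-2,2-dimethylchroman-8-yl]-4,5-dihydro-1,2-oxazol-5-yl]phenol, both epimers at the aryl-bearing ring carbon | COc1ccc(C2=NOC(c3ccc(O)cc3)C2)c2c1C[C@H](O)C(C)(C)O2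
F5 | step 9 | (2E)-1-[(3S)-3-hydroxy-5-methoxy-2,2-dimethylchroman-8-yl]-3-(4-hydroxyphenyl)prop-2-en-1-one oxime | COc1ccc(C(=NO)/C=C/c2ccc(O)cc2)c2c1C[C@H](O)C(C)(C)O2
F6 | step 3 | 2-(5-methoxy-2,2-dimethyl-2H-chromen-8-yl)-1,3-dioxolane | COc1ccc(C2OCCO2)c2c1C=CC(C)(C)O2
F7 | step 3 | 2-[(3S,4S)-3,4-epoxy-5-methoxy-2,2-dimethylchroman-8-yl]-1,3-dioxolane | COc1ccc(C2OCCO2)c2c1[C@@H]1O[C@@H]1C(C)(C)O2
F8 | step 3 | (3S)-8-(1,3-dioxolan-2-yl)-5-methoxy-2,2-dimethylchroman-3-ol | COc1ccc(C2OCCO2)c2c1C[C@H](O)C(C)(C)O2
F0 | step 4 | none | none
A1 | alternative 1 | 1-[2-hydroxy-4-methoxy-3-[[(2S)-3,3-dimethyloxiran-2-yl]methyl]phenyl]ethanone | COc1ccc(C(C)=O)c(O)c1C[C@@H]1OC1(C)C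
A2 | alternative 1 | (3E)-1-diazohex-3-ene-2,5-dione | CC(=O)/C=C/C(=O)C=[N+]=[N-]
A3 | alternative 1 | (2S)-2-(3-methoxyprop-2-yn-1-yl)-3,3-dimethyloxirane | COC#CC[C@@H]1OC1(C)C
A4 | alternative 2 | 1-[(3S,4S)-3,4-epoxy-5-methoxy-2,2-dimethylchroman-8-yl]ethanone | COc1ccc(C(C)=O)c2c1[C@@H]1O[C@@H]1C(C)(C)O2
A5 | alternative 2 | 1-(5-methoxy-2,2-dimethyl-2H-chromen-8-yl)ethanone | COc1ccc(C(C)=O)c2c1C=CC(C)(C)O2
A6 | alternative 3 | methyl (3S)-3-(tert-butyldimethylsilyloxy)-5-methoxy-2,2-dimethylchroman-8-carboxylate | COc1ccc(C(=O)OC)c2c1C[C@H](O[Si](C)(C)C(C)(C)C)C(C)(C)O2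
A7 | alternative 3 | methyl (3S)-3-(tert-butyldimethylsilyloxy)-2,2-dimethyl-5-oxo-3,4-dihydro-2H,5H-pyrano[4,3-b]pyran-8-carboxylate | COC(=O)C1=COC(=O)C2=C1OC(C)(C)[C@@H](O[Si](C)(C)C(C)(C)C)C2
A8 | alternative 3 | 1,1-dimethoxyethene | C=C(OC)OC
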